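## Retrosynthetic overview

Ring letters: A = methoxy-bearing ring, B = para-phenylene bound to the oxygen on A, C = phenol ring, D = meta-phenylene. There is no stereocentre, so the task is the 20-membered ring.
Final C–C disconnection: C4 of ring B / adjacent bridge CH2. It is made in one flask by 9-BBN hydroboration of an open-chain ring C styrene and intramolecular B-alkyl Suzuki–Miyaura coupling with a ring B bromide, and only O-debenzylation follows.
Enabling feature: this CH2 is the outer carbon of the two-carbon chain on C1 of ring C, so it can be stored as the =CH2 of a styrene on which 9-BBN places boron. C4 of ring B is para to the ether oxygen and flanked by two CH groups (an unhindered C–Br site), and the two ether oxygens and the meta-linked rings A and D are hinges that let the chain ends meet.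
The open chain is cut at C3 of ring D / bridge CH2 by the same reaction run between two molecules: the AB styrene (Br on B) serves as borane and the CD styrene (I on D) as halide, iodide before bromide.
A–O–B comes from Chan–Lam coupling of isovanillin, C–O–D from SNAr on 3-benzyloxy-4-fluorobenzaldehyde, and both vinyl groups from Wittig methylenation. All four benzene rings are bought, and the macrocycle is the only ring formed (step 7).

Key step: step 7

Remark on the chemistry: 4-fluoro-3-hydroxybenzaldehyde, 3-iodophenol, isovanillin and 4-bromophenylboronic acid are taken as catalogue chemicals. The target has no stereocentre, so only one alkene in a fallback compound carries a stereo descriptor.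

## Route

Step 1
Reactants: 1 4-fluoro-3-hydroxybenzaldehyde
Product: 2 3-(benzyloxy)-4-fluorobenzaldehyde
Conditions: BnBr, K2CO3, DMF, rt
Reagents that add atoms: benzyl bromide, BrCc1ccccc1
Why: Williamson ether synthesis, in which the phenoxide made by K2CO3 displaces bromide from benzyl bromide by SN2 while the aldehyde and the aryl fluoride do not react at this temperature.

Step 2
Reactants: 2 3-(benzyloxy)-4-fluorobenzaldehyde; 3 3-iodophenol
Product: 4 3-(benzyloxy)-4-(3-iodophenoxy)benzaldehyde
Conditions: K2CO3, DMF, 130 °C, Ar
Reagents that add atoms: none
Why: Nucleophilic aromatic substitution (SNAr, addition–elimination), in which the formyl group para to fluorine stabilises the Meisenheimer adduct of the 3-iodophenoxide while the unactivated C–I bond, which meets no transition metal, stays intact.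

Step 3
Reactants: 4 3-(benzyloxy)-4-(3-iodophenoxy)benzaldehyde
Product: 5 2-(benzyloxy)-1-(3-iodophenoxy)-4-vinylbenzene
Conditions: Ph3PCH3Br, KOtBu, THF, 0 °C → rt
Reagents that add atoms: methyltriphenylphosphonium bromide, C[P+](c1ccccc1)(c1ccccc1)c1ccccc1.[Br-]
Why: Wittig methylenation, in which the non-stabilised ylide converts the aldehyde into the terminal alkene through an oxaphosphetane while aryl iodide, benzyl ether and diaryl ether are inert to it at or below room temperature.

Step 4
Reactants: 6 isovanillin (3-hydroxy-4-methoxybenzaldehyde); 7 4-bromophenylboronic acid
Product: 8 3-(4-bromophenoxy)-4-methoxybenzaldehyde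
Conditions: Cu(OAc)2 (0.2 equiv), pyridine, 4 Å MS, CH2Cl2, O2 (1 atm), rt
Reagents that add atoms: none
Why: Chan–Lam oxidative C–O coupling, in which the aryl group passes from boron to copper and is joined to the phenoxide by reductive elimination from trivalent copper at room temperature, conditions that leave the C–Br bond and the aldehyde untouched.

Step 5
Reactants: 8 3-(4-bromophenoxy)-4-methoxybenzaldehyde
Product: 9 2-(4-bromophenoxy)-1-methoxy-4-vinylbenzene
Conditions: Ph3PCH3Br, KOtBu, THF, 0 °C → rt
Reagents that add atoms: methyltriphenylphosphonium bromide, C[P+](c1ccccc1)(c1ccccc1)c1ccccc1.[Br-]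
Why: Wittig methylenation as in step 3, to which the aryl bromide, the methyl ether and the diaryl ether are inert.

Step 6
Reactants: 9 2-(4-bromophenoxy)-1-methoxy-4-vinylbenzene; 5 2-(benzyloxy)-1-(3-iodophenoxy)-4-vinylbenzene
Product: 11 open-chain bromo styrene 2-(4-bromophenoxy)-4-{2-[3-(2-benzyloxy-4-vinylphenoxy)phenyl]ethyl}-1-methoxybenzene, via B-alkyl-9-BBN borane 10 (not isolated)
Conditions: 9, 9-BBN-H (1.0 equiv), THF, 0 °C → rt; aq Cs2CO3, 30 min; then 5, PdCl2(dppf) (5 mol %), AsPh3 (5 mol %), DMF/THF/H2O, rt
Reagents that add atoms: 9-borabicyclo[3.3.1]nonane (9-BBN-H), [H]B1C2CCCC1CCC2 (its boron bicycle is held only in intermediate 10; product 11 keeps only its hydrogen)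
Why: Anti-Markovnikov hydroboration followed by intermolecular B-alkyl Suzuki–Miyaura coupling, in which 9-BBN-H puts boron on the outer carbon of styrene 9, any leftover B–H is destroyed by aqueous base before 5 is added so that its vinyl group never meets it, and at room temperature zerovalent palladium inserts into the C–I bond on ring D far faster than into the electron-rich C–Br bond on ring B or than it draws the styrene into a Heck reaction.

Step 7
Reactants: 11 open-chain bromo styrene
Product: 13 O-benzylpakyonol (the 20-membered macrocycle with the ring C hydroxyl as benzyl ether), via ring C B-alkyl-9-BBN borane 12 (not isolated)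
Conditions: 9-BBN-H (1.3 equiv), THF, 0 °C → rt; degassed H2O; then syringe-pump addition (12 h) to PdCl2(dppf) (15 mol %), AsPh3 (15 mol %), Cs2CO3 (4 equiv), DMF/THF/H2O, 60 °C, final about 1 mM
Reagents that add atoms: 9-borabicyclo[3.3.1]nonane (9-BBN-H), [H]B1C2CCCC1CCC2 (its boron bicycle is held only in intermediate 12; product 13 keeps only its hydrogen)
Why: 9-BBN-H adds to the ring C vinyl group with boron on the outer carbon to give 12, base turns the borane into a borate, zerovalent palladium inserts into the C–Br bond at C4 of ring B, the primary alkyl group passes from boron to palladium within the same molecule, and reductive elimination from the cis aryl(alkyl)palladium species forms the C4(ring B)–CH2 bond. The closest known reaction type is the intramolecular B-alkyl Suzuki–Miyaura macrocyclisation, an established way to close large carbocycles and cyclophanes at an sp3–sp2 bond. One ring is closed, the 20-membered ring (shortest path through the four arenes), end to end through a 21-membered palladacycle whose C–Pd–C angle near 90° resembles the gauche B–C bridge of the product. A saturated sp3 chain end is chosen on purpose, since by an estimate from standard bond lengths an anti bridge or an E-alkene between the para-linked rings B and C would hold the two ether oxygens about 12 Å apart, while the A–CH2CH2–D half can span about 11 Å at most. No stereocentre is formed; the step needs terminal regioselectivity in the hydroboration (secured by the bulk of 9-BBN and by the electron-donating para oxygen on ring C, both of which disfavour boron at the benzylic carbon), ring closure over chain growth (secured by slow addition of 12 to the hot catalyst, by the ether and meta-arene hinges, and by there being only one C–B and one C–Br site), and reductive elimination over β-hydride elimination (secured by the wide bite angle of dppf). The bridge is delivered at its final oxidation level, so that no alkene, carbonyl, sulfur or phosphorus residue has to be removed from the macrocycle.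

Step 8
Reactants: 13 O-benzylpakyonol
Product: 14 pakyonol
Conditions: H2 (1 atm), 10% Pd/C, EtOAc/MeOH, rt
Reagents that add atoms: none
Why: Catalytic hydrogenolysis of the benzylic C–O bond on palladium frees the ring C phenol, while the diaryl ethers, the methyl ether and the saturated bridges are inert under one atmosphere of hydrogen.

## Compound list

1 | 4-fluoro-3-hydroxybenzaldehyde | O=Cc1ccc(F)c(O)c1 | starting material
2 | 3-(benzyloxy)-4-fluorobenzaldehyde | O=Cc1ccc(F)c(OCc2ccccc2)c1 | intermediate
3 | 3-iodophenol | Oc1cccc(I)c1 | starting material
4 | 3-(benzyloxy)-4-(3-iodophenoxy)benzaldehyde | O=Cc1ccc(Oc2cccc(I)c2)c(OCc2ccccc2)c1 | intermediate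
5 | 2-(benzyloxy)-1-(3-iodophenoxy)-4-vinylbenzene (CD fragment) | C=Cc1ccc(Oc2cccc(I)c2)c(OCc2ccccc2)c1 | intermediate
6 | isovanillin (3-hydroxy-4-methoxybenzaldehyde) | COc1ccc(C=O)cc1O | starting material
7 | 4-bromophenylboronic acid | OB(O)c1ccc(Br)cc1 | starting material
8 | 3-(4-bromophenoxy)-4-methoxybenzaldehyde | COc1ccc(C=O)cc1Oc1ccc(Br)cc1 | intermediate
9 | 2-(4-bromophenoxy)-1-methoxy-4-vinylbenzene (AB fragment) | COc1ccc(C=C)cc1Oc1ccc(Br)cc1 | intermediate
10 | 9-{2-[3-(4-bromophenoxy)-4-methoxyphenyl]ethyl}-9-borabicyclo[3.3.1]nonane | COc1ccc(CCB2C3CCCC2CCC3)cc1Oc1ccc(Br)cc1 | intermediate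
11 | 2-(4-bromophenoxy)-4-{2-[3-(2-benzyloxy-4-vinylphenoxy)phenyl]ethyl}-1-methoxybenzene (open-chain bromo styrene) | COc1ccc(CCc2cccc(Oc3ccc(C=C)cc3OCc3ccccc3)c2)cc1Oc1ccc(Br)cc1 | intermediate
12 | 9-{2-[3-benzyloxy-4-(3-{2-[3-(4-bromophenoxy)-4-methoxyphenyl]ethyl}phenoxy)phenyl]ethyl}-9-borabicyclo[3.3.1]nonane | COc1ccc(CCc2cccc(Oc3ccc(CCB4C5CCCC4CCC5)cc3OCc3ccccc3)c2)cc1Oc1ccc(Br)cc1 | intermediate
13 | O-benzylpakyonol | COc1ccc2cc1Oc1ccc(cc1)CCc1ccc(c(OCc3ccccc3)c1)Oc1cccc(c1)CC2 | intermediate
14 | pakyonol | COc1ccc2cc1Oc1ccc(cc1)CCc1ccc(c(O)c1)Oc1cccc(c1)CC2 | target

## Step count and risks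

Total step count: 8.
Longest linear sequence: 6 steps (1 → 2 → 3 → 6 → 7 → 8). The second branch (steps 4 and 5) joins at step 6.

**First risk, step 7.**
- What may go wrong: ring closure may be outrun by coupling between molecules (chain growth). The borane may also be lost by protodeboronation or, after transfer to palladium, by β-hydride elimination, because insertion into the electron-rich C–Br bond is slow.
- Fallback: no boron is used and the alkene itself is the reacting group. It sets out from 11.
- An intramolecular Mizoroki–Heck reaction (Pd(OAc)2, P(o-tol)3, K2CO3, Bu4NBr, DMF, 100 °C, high dilution) joins the same two carbons and should give the macrocyclic (Z)-stilbene benzyl ether F1.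
- The Z geometry is expected because the carbopalladated ring can lose either hydrogen of the new CH2, and the E rod is too long for the ring. The geometry is of no consequence.
- Hydrogenation (H2, Pd/C, EtOAc/MeOH) then saturates the alkene and cleaves the benzyl ether in one operation, which comes back to the route at 14.

**Second risk, step 6.**
- What may go wrong: the vinyl group of the iodide partner may be drawn into the reaction, either by hydroboration from residual B–H or by Heck-type arylation. Part of the catalyst may also insert into the C–Br bond, which starts self-coupling of the borane.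
- Fallback: the vinyl group is kept out of the coupling and the order of events is changed. It sets out from 4 and from 9.
- Borane 10, made from 9 as before, is coupled with an excess of iodo aldehyde 4 (PdCl2(dppf), Cs2CO3, DMF/THF/H2O, rt) to give the open-chain bromo aldehyde F2.
- Wittig methylenation of F2 (Ph3PCH3Br, KOtBu, THF) comes back to the route at 11.

**Third risk, step 4.**
- What may go wrong: the oxidative coupling may stall through protodeboronation or oxidative hydroxylation of the boronic acid, and through chelation of copper by the ortho-methoxy phenoxide.
- Fallback: the oxidative boronic acid coupling is replaced by a halide-based Ullmann-type ether synthesis. It sets out from 6.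
- Heating with an excess of 1-bromo-4-iodobenzene (CuI, N,N-dimethylglycine, Cs2CO3, dioxane, 90 °C) should engage the C–I bond first.
- The bromide of the product is further deactivated by the new para oxygen.
- This comes back to the route at 8 and makes no new compound (F0).

Further compounds
F1 | step 7 | macrocyclic (Z)-stilbene benzyl ether (O-benzylpakyonol with a Z-CH=CH bridge between rings B and C) | COc1ccc2cc1Oc1ccc(cc1)/C=C\c1ccc(c(OCc3ccccc3)c1)Oc1cccc(c1)CC2
F2 | step 6 | open-chain bromo aldehyde 3-(benzyloxy)-4-(3-{2-[3-(4-bromophenoxy)-4-methoxyphenyl]ethyl}phenoxy)benzaldehyde | COc1ccc(CCc2cccc(Oc3ccc(C=O)cc3OCc3ccccc3)c2)cc1Oc1ccc(Br)cc1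
F0 | step 4 | none | none
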